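**Plan**

- Retrosynthesis (ring numbered so that C2 carries the isobutyryl group, C1, C3 and C5 the oxygens, C4 and C6 the prenyl pairs): the four C4/C6–CH2 bonds to the prenyl groups are cut first, then the ring bond C1–C2, last the bond from C2 to the isobutyryl carbonyl.
- Enabling feature: oxygen on every second ring carbon (C1, C3, C5) and an acyl group on C2 mark the ring as a folded, isobutyryl-primed 3,5,7-triketo acid closed by Claisen condensation. A 4-hydroxy-2-pyranone is the bench-stable form of that chain.
- Forward: the chain is completed by acylating the 6-methyl group of a commercial pyranone (step 1). Mg(OMe)2 then opens the lactone and closes the only ring of the target, the six-membered carbocycle (step 2). The four prenyl groups are attached last (step 3).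
- Stereochemistry: none has to be set. C4 and C6 each bear two identical prenyl groups and the target is achiral.

Key step: step 2

Remark: the target is taken to be exactly the structure of the given SMILES, the 4,4,6,6-tetraprenyl acyltrione (one prenyl group more than colupulone), drawn as one of its freely interconverting enol tautomers.

**Route**

Step 1
Reactants: 1 4-hydroxy-6-methyl-2H-pyran-2-one; 2 methyl 2-methylpropanoate
Product: 4 4-hydroxy-6-(3-methyl-2-oxobutyl)-2H-pyran-2-one, via dilithium pyranone dianion 3 (not isolated)
Conditions: 1 (2.0 equiv), LiN(iPr)2 (4.0 equiv), THF/DMPU, −78 → 0 °C; then 2 (1.0 equiv), −78 °C → rt; 1 M HCl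
Reagents that add atoms: methyl 2-methylpropanoate (2), COC(=O)C(C)C
Why: The amide base removes first the 4-OH proton and then a proton of the vinylogous 6-methyl group, and the dianion reacts at its carbon terminus with the ester in a crossed Claisen acylation, the second equivalent of dianion taking up the proton of the more acidic β-diketone product so that no free amide base is left to enolize the ester.

Step 2
Reactants: 4 4-hydroxy-6-(3-methyl-2-oxobutyl)-2H-pyran-2-one
Product: 7 2-methyl-1-(2,4,6-trihydroxyphenyl)propan-1-one, via triketo ester magnesium chelate 5 (not isolated), via cyclic trione 6 (not isolated)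
Conditions: Mg(OMe)2 (6 equiv), dry MeOH, reflux, Ar; then cold 1 M HCl
Reagents that add atoms: none
Why: Methoxide adds to the lactone carbonyl of 4 and the ring opens to methyl 8-methyl-3,5,7-trioxononanoate 5, which the divalent magnesium ion holds as a chelated polyenolate; the methylene between the C5 and C7 ketones of this chain then attacks the ester carbonyl and methoxide leaves, forming ring bond C1–C2 and the trione 6, whose enolization to the aromatic 7 makes the sequence irreversible. The closest known reaction type is the magnesium alkoxide-mediated intramolecular Claisen (Dieckmann-type) condensation of 3,5,7-triketo esters and of 6-(2-oxoalkyl)-4-hydroxy-2-pyranones to acylphloroglucinols. The six-membered carbocycle closes in the 6-exo-trig mode, the ester C=O lying outside the new ring, and the enolate may take part through either of its two ketone oxygens. No stereocentre is formed. The step needs Claisen closure to win over aldol closure of the ester α-carbon onto the isopropyl ketone, which would lead to a resorcylate, and over retro-Claisen cleavage of the chain. This is secured by the electrophile being a methyl ester and not a carboxylate in water-free methanol, by chelation that ties the diketone oxygens together and activates the ester, and by the α-branch that shields the isopropyl ketone as an aldol acceptor.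

Step 3
Reactants: 7 2-methyl-1-(2,4,6-trihydroxyphenyl)propan-1-one; 8 1-bromo-3-methylbut-2-ene
Product: 12 5-hydroxy-4-(2-methylpropanoyl)-2,2,6,6-tetrakis(3-methylbut-2-en-1-yl)cyclohex-4-ene-1,3-dione (the target), via monoprenyl ketone 9 (not isolated), via deoxycohumulone 10 (not isolated), via colupulone 11 (not isolated)
Conditions: NaOMe (6.5 equiv), 8 (6 equiv, in portions), degassed MeOH, 0 °C → rt, Ar; then 1 M HCl
Reagents that add atoms: 1-bromo-3-methylbut-2-ene (8), CC(C)=CCBr
Why: This is an exhaustive phenoxide and enolate C-alkylation (SN2 at the primary carbon of the allylic bromide, favoured over O-alkylation in the hydrogen-bonding solvent), in which the first two prenyl groups enter the free ring positions, the next two dearomatize the ring at C4 and C6, and alkylation should end at the tetraprenyl stage because the product is a delocalized, weakly nucleophilic acyltrione enolate with no ring C–H left; no stereocentre arises since each quaternary carbon carries two identical groups.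

**Compound list**

1 | 4-hydroxy-6-methyl-2H-pyran-2-one | CC1=CC(O)=CC(=O)O1 | starting material
2 | methyl 2-methylpropanoate | COC(=O)C(C)C | starting material
3 | dilithium dianion of 1 (4-olate, 6-methylide) | [Li+].[Li+].[CH2-]C1=CC([O-])=CC(=O)O1 | intermediate (not isolated)
4 | 4-hydroxy-6-(3-methyl-2-oxobutyl)-2H-pyran-2-one | CC(C)C(=O)CC1=CC(O)=CC(=O)O1 | intermediate
5 | methyl 8-methyl-3,5,7-trioxononanoate (present as its magnesium chelate) | COC(=O)CC(=O)CC(=O)CC(=O)C(C)C | intermediate (not isolated)
6 | 2-(2-methylpropanoyl)cyclohexane-1,3,5-trione | CC(C)C(=O)C1C(=O)CC(=O)CC1=O | intermediate (not isolated)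
7 | 2-methyl-1-(2,4,6-trihydroxyphenyl)propan-1-one | CC(C)C(=O)c1c(O)cc(O)cc1O | intermediate
8 | 1-bromo-3-methylbut-2-ene | CC(C)=CCBr | starting material
9 | 2-methyl-1-[2,4,6-trihydroxy-3-(3-methylbut-2-en-1-yl)phenyl]propan-1-one | CC(C)C(=O)c1c(O)cc(O)c(CC=C(C)C)c1O | intermediate (not isolated)
10 | 2-methyl-1-[2,4,6-trihydroxy-3,5-bis(3-methylbut-2-en-1-yl)phenyl]propan-1-one (deoxycohumulone) | CC(C)C(=O)c1c(O)c(CC=C(C)C)c(O)c(CC=C(C)C)c1O | intermediate (not isolated)
11 | 3,5-dihydroxy-2-(2-methylpropanoyl)-4,6,6-tris(3-methylbut-2-en-1-yl)cyclohexa-2,4-dien-1-one (colupulone) | CC(C)C(=O)C1=C(O)C(CC=C(C)C)=C(O)C(CC=C(C)C)(CC=C(C)C)C1=O | intermediate (not isolated)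
12 | 5-hydroxy-4-(2-methylpropanoyl)-2,2,6,6-tetrakis(3-methylbut-2-en-1-yl)cyclohex-4-ene-1,3-dione | CC(C)=CCC1(CC=C(C)C)C(=O)C(C(=O)C(C)C)=C(O)C(CC=C(C)C)(CC=C(C)C)C1=O | target

**Count**

Total steps: 3. Longest linear sequence: 3 steps.

**Steps most likely to fail**

Step 3 is the most exposed. O-alkylation, followed by ring closure of the prenyl ethers to chromans, may compete with C-alkylation. Methanolysis of the bromide may outrun the slow third and fourth alkylations, so that partly prenylated material remains, and the electron-rich intermediates may be oxidized by traces of air. The fallback sets out from 7 and comes back at 12. The two aromatic prenyl groups would be introduced by Friedel–Crafts alkylation with 2-methylbut-3-en-2-ol and BF3·OEt2 in dioxane at room temperature, which avoids phenoxide chemistry altogether, and deoxycohumulone 10 would this time be isolated and purified. The two quaternary centres would then be built by a Tsuji–Trost reaction with methyl 3-methylbut-2-en-1-yl carbonate (COC(=O)OCC=C(C)C) and Pd(PPh3)4 (zerovalent palladium) in THF. Under these conditions any O-prenyl ether is re-ionized by the catalyst and funnelled to the C-prenyl product, and attack at the unsubstituted allyl terminus should give the linear prenyl group.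

Step 1 comes second. Proton transfer may win over acyl transfer: the dianion may deprotonate the α-hydrogen of the hindered ester or be quenched by the newly formed β-diketone, and the dilithium salt may be too poorly soluble to react cleanly. The fallback sets out from 1 and comes back at 4. The dianion 3 would be added to 2-methylpropanal in an aldol addition, a faster reaction whose alkoxide product consumes no further base, to give racemic 4-hydroxy-6-(2-hydroxy-3-methylbutyl)-2H-pyran-2-one F1. Jones oxidation (CrO3, H2SO4, acetone, 0 °C) of the secondary alcohol would then give 4 and remove the carbinol stereocentre.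

Step 2 comes third. Aldol closure of the ester α-carbon onto the isopropyl ketone, methoxide cleavage of the polyketo chain, or reclosure of the opened chain to the pyranone on acidification may divert material. The fallback sets out from 2 and comes back at 7; it gives up the chain folding and is held in reserve only. Saponification (LiOH, THF/H2O, then HCl) would give 2-methylpropanoic acid F2, which would acylate commercial benzene-1,3,5-triol in BF3·OEt2 at 80 °C in a Friedel–Crafts acylation to give 7 directly.

**Further compounds**

F0 | step 3 | none | none
F1 | step 1 | 4-hydroxy-6-(2-hydroxy-3-methylbutyl)-2H-pyran-2-one (racemic) | CC(C)C(O)CC1=CC(O)=CC(=O)O1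
F2 | step 2 | 2-methylpropanoic acid | CC(C)C(=O)O
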